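**Plan**
1. Cuts: first the five O-isopropyl bonds of a protected precursor. Next, in the 6-linked (acacetin) half, C4a–C4, C4–C3 and O1–C2, which takes that pyrone apart into an o-iodophenol, CO and 4-ethynylanisole. Last, the C6–C8'' biaryl bond, which leads to 8''-iodo-tri-O-isopropylapigenin and a 2,6-diisopropoxy-4-silyloxyphenylzinc chloride.
2. Enabling feature (flavone numbering; unprimed = acacetin half, double-primed = apigenin half): without O1–C2–C3–C4, ring A of the acacetin half (C4a, C5, C6, C7, C8, C8a) is a 4-aryl-3,5-dialkoxyphenol. It has a local mirror plane through C6 and C8a, so the two open carbons next to the phenol oxygen are equivalent. Whichever takes the iodine becomes C4a and the other becomes C8.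
3. Forward order: apigenin supplies the 8-linked half with all three rings in place, and a Negishi coupling makes the biaryl bond. Desilylation and mono-iodination prepare the only ring-forming step, which closes the acacetin pyrone and brings in C4, C3, C2 and the methoxylated ring B. BCl3 then frees the five phenols and leaves the methyl ether.
4. Stereochemistry: the target has no stereocentre, so none has to be set.

Key step: step 8

Assumption: the target SMILES carries no axial descriptor. The hindered C6–C8'' axis is therefore formed without control, and the biaryls from 12 onward are taken as racemic atropisomers.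

**Step 1**
Reactants: 1 apigenin
Product: 2 5,7,4'-triisopropoxyflavone (tri-O-isopropylapigenin)
Conditions: 2-bromopropane (excess), K2CO3, DMF, 80 °C
Reagents that add atoms: 2-bromopropane, CC(C)Br
Why: Williamson etherification of all three phenols, where excess secondary bromide, a polar aprotic solvent and heat are what is normally needed to alkylate the chelated 5''-OH fully.

**Step 2**
Reactants: 2 5,7,4'-triisopropoxyflavone
Product: 3 8-iodo-5,7,4'-triisopropoxyflavone
Conditions: NIS (1.05 equiv), CF3CO2H (cat.), MeCN, 0 °C → rt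
Reagents that add atoms: N-iodosuccinimide, O=C1CCC(=O)N1I
Why: Electrophilic aromatic iodination of fully O-alkylated 5,7-dioxygenated flavones is known to go to C8, and here C6'' is also flanked by two isopropoxy groups, whereas C8'' has the tied-back ring oxygen O1'' on one side.

**Step 3**
Reactants: 4 1,3-diisopropoxybenzene
Product: 6 3,5-diisopropoxyphenol, via aryl pinacol boronate 5 (not isolated)
Conditions: [Ir(OMe)(cod)]2 (1.5 mol %), dtbpy (3 mol %), B2pin2 (0.6 equiv), hexane, 80 °C; then 2KHSO5·KHSO4·K2SO4, acetone/H2O, rt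
Reagents that add atoms: bis(pinacolato)diboron, CC1(C)OB(OC1(C)C)B1OC(C)(C)C(C)(C)O1 (boryl group of 5); potassium peroxymonosulfate, [K+].[O-]S(=O)(=O)OO (phenol oxygen of 6)
Why: Sterically governed iridium-catalysed C–H borylation reaches only C5–H, the one ring hydrogen without an ortho substituent, and the one-pot oxidation of the aryl boronate converts C–B into C–OH at the same carbon.

**Step 4**
Reactants: 6 3,5-diisopropoxyphenol
Product: 7 (3,5-diisopropoxyphenoxy)triisopropylsilane
Conditions: iPr3SiCl, imidazole, DMF, rt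
Reagents that add atoms: triisopropylsilyl chloride, CC(C)[Si](Cl)(C(C)C)C(C)C
Why: Standard phenol silylation, with the bulky and poorly coordinating triisopropylsilyl ether chosen because it shields its two neighbouring ring carbons and does not direct lithiation.

**Step 5**
Reactants: 7 (3,5-diisopropoxyphenoxy)triisopropylsilane, 3 8-iodo-5,7,4'-triisopropoxyflavone
Product: 10 8-[2,6-diisopropoxy-4-(triisopropylsilyloxy)phenyl]-5,7,4'-triisopropoxyflavone, via aryllithium 8 (not isolated), via arylzinc chloride 9 (not isolated)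
Conditions: 7 (1.5 equiv), n-BuLi, TMEDA, THF, 0 °C → rt; ZnCl2, THF, 0 °C → rt; then 3, Pd2(dba)3 (2 mol %), RuPhos (8 mol %), THF/NMP, 80 °C
Reagents that add atoms: n-butyllithium, [Li]CCCC (lithium of 8); zinc chloride, Cl[Zn]Cl (zinc and chlorine of 9)
Why: Directed ortho-metalation takes the carbon between the two isopropoxy groups, as in 1,3-diisopropoxybenzene itself, and Negishi coupling of the derived arylzinc chloride with a bulky dialkylbiarylphosphine–palladium catalyst is an established route to tetra-ortho-substituted biaryls that avoids the protodeboronation of 2,6-dialkoxyarylboron reagents and leaves the flavone carbonyl untouched.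

**Step 6**
Reactants: 10 8-[2,6-diisopropoxy-4-(triisopropylsilyloxy)phenyl]-5,7,4'-triisopropoxyflavone
Product: 11 8-(4-hydroxy-2,6-diisopropoxyphenyl)-5,7,4'-triisopropoxyflavone
Conditions: Bu4NF, AcOH (1:1), THF, 0 °C → rt
Reagents that add atoms: none
Why: Fluoride-induced cleavage of an unhindered aryl silyl ether is fast even when buffered, and neither the isopropyl ethers nor the pyrone respond to these conditions.

**Step 7**
Reactants: 11 8-(4-hydroxy-2,6-diisopropoxyphenyl)-5,7,4'-triisopropoxyflavone
Product: 12 8-(4-hydroxy-3-iodo-2,6-diisopropoxyphenyl)-5,7,4'-triisopropoxyflavone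
Conditions: NIS (1.0 equiv), CH2Cl2, −20 → 0 °C
Reagents that add atoms: N-iodosuccinimide, O=C1CCC(=O)N1I
Why: In this electrophilic phenol iodination the free-phenol ring with its three oxygen donors is by far the most nucleophilic arene, its para carbon is blocked by the biaryl bond and its two ortho carbons are equivalent, so one equivalent of NIS without acid should give a single mono-iodide.

**Step 8**
Reactants: 12 8-(4-hydroxy-3-iodo-2,6-diisopropoxyphenyl)-5,7,4'-triisopropoxyflavone, 13 4-ethynylanisole, 14 carbon monoxide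
Product: 17 penta-O-isopropyl ether of the target (5,7,5'',7'',4'''-pentaisopropoxy-4'-methoxy-6,8''-biflavone), via ynone 15 (not isolated), via diethylamino enaminone 16 (not isolated)
Conditions: PdCl2(PPh3)2 (5 mol %), 13 (2 equiv), CO (20 bar), Et2NH, 120 °C
Reagents that add atoms: diethylamine, CCNCC (Et2N group of 16, released again on ring closure)
Why: Zerovalent palladium, formed from PdCl2(PPh3)2 under CO and amine, adds oxidatively to the C4a–I bond of 12, CO inserts to give an aroylpalladium iodide, and the amine-deprotonated alkyne is transferred and reductively eliminated to ynone 15, which makes C4a–C4 and C4–C3. Diethylamine then adds in conjugate fashion at C2 to give enaminone 16, and the neighbouring phenol oxygen displaces the amine by addition–elimination, a 6-endo closure (6-endo-trig on 16, 6-endo-dig if counted from 15) that forms O1–C2 and completes the pyrone. The reaction type is the known palladium-catalysed carbonylative annulation of o-iodophenols with terminal alkynes to flavones, that is, a copper-free carbonylative Sonogashira coupling followed by cyclisation. Three selectivities are needed: CO insertion before alkyne transfer (20 bar CO, no copper, and an electron-rich, doubly ortho-flanked aryl group that migrates readily to CO), capture of the aroylpalladium by the alkyne and not by the amine (excess 13), and 6-endo instead of 5-exo closure (in 16 the electrophilic carbon is C2, which shuts off the aurone path). No stereocentre is formed, and the crowded biaryl axis already present in 12 stays racemic. The existing apigenin pyrone can add diethylamine only reversibly and recloses under the same conditions, and the isopropyl ethers are inert.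

**Step 9**
Reactants: 17 penta-O-isopropyl ether of the target
Product: 18 target, 4'-O-methylagathisflavone (5,7,5'',7'',4'''-pentahydroxy-4'-methoxy-6,8''-biflavone)
Conditions: BCl3 (excess), CH2Cl2, −78 °C → rt; aq. HCl work-up
Reagents that add atoms: none
Why: In this Lewis-acid ether cleavage BCl3 binds the ether oxygens and chloride removes a secondary isopropyl group through a cation-like transition state much faster than a methyl group that has no neighbouring carbonyl, so the 4'-methyl ether should remain, and the cold aprotic medium avoids the Wessely–Moser ring opening that could exchange the 6- and 8-linkages.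

**Compound list**
1 | apigenin | O=c1cc(-c2ccc(O)cc2)oc2cc(O)cc(O)c12 | starting material
2 | 5,7,4'-triisopropoxyflavone | CC(C)Oc1ccc(cc1)-c1cc(=O)c2c(OC(C)C)cc(OC(C)C)cc2o1 | intermediate
3 | 8-iodo-5,7,4'-triisopropoxyflavone | CC(C)Oc1ccc(cc1)-c1cc(=O)c2c(OC(C)C)cc(OC(C)C)c(I)c2o1 | intermediate
4 | 1,3-diisopropoxybenzene | CC(C)Oc1cccc(OC(C)C)c1 | starting material
5 | 2-(3,5-diisopropoxyphenyl)-4,4,5,5-tetramethyl-1,3,2-dioxaborolane | CC(C)Oc1cc(OC(C)C)cc(c1)B1OC(C)(C)C(C)(C)O1 | intermediate
6 | 3,5-diisopropoxyphenol | CC(C)Oc1cc(O)cc(OC(C)C)c1 | intermediate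
7 | (3,5-diisopropoxyphenoxy)triisopropylsilane | CC(C)Oc1cc(OC(C)C)cc(O[Si](C(C)C)(C(C)C)C(C)C)c1 | intermediate
8 | 2,6-diisopropoxy-4-(triisopropylsilyloxy)phenyllithium | [Li]c1c(OC(C)C)cc(O[Si](C(C)C)(C(C)C)C(C)C)cc1OC(C)C | intermediate
9 | 2,6-diisopropoxy-4-(triisopropylsilyloxy)phenylzinc chloride | Cl[Zn]c1c(OC(C)C)cc(O[Si](C(C)C)(C(C)C)C(C)C)cc1OC(C)C | intermediate
10 | 8-[2,6-diisopropoxy-4-(triisopropylsilyloxy)phenyl]-5,7,4'-triisopropoxyflavone | CC(C)Oc1ccc(cc1)-c1cc(=O)c2c(OC(C)C)cc(OC(C)C)c(-c3c(OC(C)C)cc(O[Si](C(C)C)(C(C)C)C(C)C)cc3OC(C)C)c2o1 | intermediate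
11 | 8-(4-hydroxy-2,6-diisopropoxyphenyl)-5,7,4'-triisopropoxyflavone | CC(C)Oc1ccc(cc1)-c1cc(=O)c2c(OC(C)C)cc(OC(C)C)c(-c3c(OC(C)C)cc(O)cc3OC(C)C)c2o1 | intermediate
12 | 8-(4-hydroxy-3-iodo-2,6-diisopropoxyphenyl)-5,7,4'-triisopropoxyflavone (racemic axis) | CC(C)Oc1ccc(cc1)-c1cc(=O)c2c(OC(C)C)cc(OC(C)C)c(-c3c(OC(C)C)cc(O)c(I)c3OC(C)C)c2o1 | intermediate
13 | 4-ethynylanisole | COc1ccc(C#C)cc1 | starting material
14 | carbon monoxide | [C-]#[O+] | starting material
15 | 8-{4-hydroxy-2,6-diisopropoxy-3-[3-(4-methoxyphenyl)prop-2-ynoyl]phenyl}-5,7,4'-triisopropoxyflavone | COc1ccc(cc1)C#CC(=O)c1c(O)cc(OC(C)C)c(c1OC(C)C)-c1c(OC(C)C)cc(OC(C)C)c2c1oc(cc2=O)-c1ccc(OC(C)C)cc1 | intermediate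
16 | 8-{3-[3-(diethylamino)-3-(4-methoxyphenyl)prop-2-enoyl]-4-hydroxy-2,6-diisopropoxyphenyl}-5,7,4'-triisopropoxyflavone (transient, alkene geometry not fixed) | CCN(CC)C(=CC(=O)c1c(O)cc(OC(C)C)c(c1OC(C)C)-c1c(OC(C)C)cc(OC(C)C)c2c1oc(cc2=O)-c1ccc(OC(C)C)cc1)c1ccc(OC)cc1 | intermediate
17 | 5,7,5'',7'',4'''-pentaisopropoxy-4'-methoxy-6,8''-biflavone | COc1ccc(cc1)-c1cc(=O)c2c(OC(C)C)c(-c3c(OC(C)C)cc(OC(C)C)c4c(=O)cc(-c5ccc(OC(C)C)cc5)oc34)c(OC(C)C)cc2o1 | intermediate
18 | 4'-O-methylagathisflavone (CNP0302154.0) | COc1ccc(-c2cc(=O)c3c(O)c(-c4c(O)cc(O)c5c(=O)cc(-c6ccc(O)cc6)oc45)c(O)cc3o2)cc1 | target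

**Total step count:** 9
**Longest linear sequence:** 7 steps (3, 4, 5, 6, 7, 8, 9 from 4, or 1, 2, 5, 6, 7, 8, 9 from 1)

**Steps most likely to fail**

Step 5. Palladium must carry two aryl groups with four ortho oxygen substituents between them. Transmetalation and reductive elimination may therefore be slower than hydrodeiodination of the flavone partner or homocoupling of the zinc reagent.
The fallback sets out from 3 and 7, returns at 10, and reverses the polarity of the coupling.
- Miyaura borylation of 3 (B2pin2, PdCl2(dppf), KOAc, dioxane, 90 °C) should give 5,7,4'-triisopropoxyflavone-8-boronic acid pinacol ester F1.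
- Lithiation of 7 as in step 5 and quenching of 8 with I2 should give (4-iodo-3,5-diisopropoxyphenoxy)triisopropylsilane F2.
- Suzuki–Miyaura coupling of F1 with F2 (Pd(OAc)2, SPhos, K3PO4, toluene/H2O, 100 °C) leads back to 10.

The bulkier diisopropoxyaryl group then reaches palladium by oxidative addition, which tolerates crowding better than transmetalation. The boron sits on a carbon flanked by only one freely rotating alkoxy group.

Step 8. Three things may go wrong:
- the alkyne may be transferred before CO inserts, followed by cyclisation onto the triple bond;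
- the aroylpalladium may be intercepted by diethylamine;
- oxidative addition at the electron-rich, doubly flanked C–I bond may be slow, with reductive loss of iodine.

The fallback sets out from 11 (step 7 is then not needed), returns at 17, and builds the pyrone without palladium.
- Friedel–Crafts C-acetylation ortho to the phenol (Ac2O, BF3·OEt2, 0 → 50 °C) should give 8-(3-acetyl-4-hydroxy-2,6-diisopropoxyphenyl)-5,7,4'-triisopropoxyflavone F3.
- Direct C-aroylation of its lithium enolate, the one-flask variant of the Baker–Venkataraman sequence (LiN(SiMe3)2 in excess, 4-methoxybenzoyl chloride, THF, −78 °C), should give the 1-aryl-3-(4-methoxyphenyl)propane-1,3-dione F4.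
- Acid-catalysed cyclodehydration (cat. H2SO4, AcOH, 90 °C) closes O1–C2 and gives 17.

Step 2. The iodination may be shared between C8'' and C6'' or spill over onto ring B, and such mixtures would be hard to separate.
The fallback sets out from 6, returns at 3 (steps 1 and 2 are then not needed), and fixes the iodine before the pyrone exists.
- C-acetylation of 6 (Ac2O, BF3·OEt2) should give 2-hydroxy-4,6-diisopropoxyacetophenone F5.
- Iodination (NIS, MeCN, 0 °C) should go ortho to the free hydroxyl group, away from the carbon between the two isopropoxy groups, and give 2-hydroxy-3-iodo-4,6-diisopropoxyacetophenone F6.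
- Enolate aroylation (LiN(SiMe3)2, commercial 4-isopropoxybenzoyl chloride, THF, −78 °C) should give 1-(2-hydroxy-3-iodo-4,6-diisopropoxyphenyl)-3-(4-isopropoxyphenyl)propane-1,3-dione F7.
- Cyclodehydration (cat. H2SO4, AcOH, 90 °C) turns the iodinated carbon next to the phenol oxygen into C8'' of 3.

**Further compounds**
F1 | step 5 | 5,7,4'-triisopropoxyflavone-8-boronic acid pinacol ester | CC(C)Oc1ccc(cc1)-c1cc(=O)c2c(OC(C)C)cc(OC(C)C)c(B3OC(C)(C)C(C)(C)O3)c2o1
F2 | step 5 | (4-iodo-3,5-diisopropoxyphenoxy)triisopropylsilane | CC(C)Oc1cc(O[Si](C(C)C)(C(C)C)C(C)C)cc(OC(C)C)c1I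
F3 | step 8 | 8-(3-acetyl-4-hydroxy-2,6-diisopropoxyphenyl)-5,7,4'-triisopropoxyflavone | CC(=O)c1c(O)cc(OC(C)C)c(c1OC(C)C)-c1c(OC(C)C)cc(OC(C)C)c2c1oc(cc2=O)-c1ccc(OC(C)C)cc1
F4 | step 8 | 1-[6-hydroxy-2,4-diisopropoxy-3-(5,7,4'-triisopropoxyflavon-8-yl)phenyl]-3-(4-methoxyphenyl)propane-1,3-dione | COc1ccc(cc1)C(=O)CC(=O)c1c(O)cc(OC(C)C)c(c1OC(C)C)-c1c(OC(C)C)cc(OC(C)C)c2c1oc(cc2=O)-c1ccc(OC(C)C)cc1
F5 | step 2 | 2-hydroxy-4,6-diisopropoxyacetophenone | CC(=O)c1c(O)cc(OC(C)C)cc1OC(C)C
F6 | step 2 | 2-hydroxy-3-iodo-4,6-diisopropoxyacetophenone | CC(=O)c1c(O)c(I)c(OC(C)C)cc1OC(C)C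
F7 | step 2 | 1-(2-hydroxy-3-iodo-4,6-diisopropoxyphenyl)-3-(4-isopropoxyphenyl)propane-1,3-dione | CC(C)Oc1ccc(cc1)C(=O)CC(=O)c1c(O)c(I)c(OC(C)C)cc1OC(C)C
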